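## Retrosynthetic overview

1. The dihydrofuran ring is formed last: the C2–O1 bond closes by 5-exo addition of the ring-A phenol to a para-quinone methide of ring B, trans to the C-3 aroyl group.
2. Key C–C bond, C3–C(=O): 2,4-dihydroxybenzaldehyde serves as an acyl anion equivalent (chelated acyl–rhodium hydride) and acylates the benzylic carbon of a 2-hydroxystilbene. In polar terms that carbon is the ortho-quinone-methide (acceptor) carbon of ring A, so two acceptor carbons are joined; the chiral catalyst sets C-3.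
3. The stilbene–chalcone precursor comes from a Heck coupling (stilbene) followed by a Claisen–Schmidt condensation (enone), both carried out before any stereocentre exists.
4. The four aromatic rings arrive intact from four commercial phenols; the only protecting group is a transient acetate.

Assumption: the target SMILES encodes the (2S,3S)-2,3-trans isomer; DTBM-SEGPHOS is used as the ligand antipode that gives (R) at the new ketone α-carbon.

Ring letters: A = benzo ring of the benzofuran; B = 4-hydroxyphenyl on C-2; C = 2,4-dihydroxyphenyl of the C-3 ketone; D = 2,4-dihydroxyphenyl of the enone.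

## Route

Step 1
Reactants: 1 4-hydroxy-3-iodobenzaldehyde; 2 4-ethenylphenyl acetate (4-acetoxystyrene)
Product: 3 4-[(E)-2-(5-formyl-2-hydroxyphenyl)ethenyl]phenyl acetate
Conditions: Pd(OAc)2 (2 mol%), P(o-tol)3 (4 mol%), Et3N (2.5 equiv), DMF, 90 °C
Reagents that add atoms: none
Why: Mizoroki–Heck reaction, in which zerovalent palladium inserts into the C–I bond of 1, the aryl group adds to the unsubstituted alkene carbon of 2 and syn β-hydride elimination gives the (E)-stilbene; no stereocentre is formed.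

Step 2
Reactants: 3 4-[(E)-2-(5-formyl-2-hydroxyphenyl)ethenyl]phenyl acetate; 4 1-(2,4-dihydroxyphenyl)ethanone
Product: 7 (E)-1-(2,4-dihydroxyphenyl)-3-{4-hydroxy-3-[(E)-2-(4-hydroxyphenyl)ethenyl]phenyl}prop-2-en-1-one, via deacetylated stilbene aldehyde 5 (not isolated), via aldol adduct 6 (not isolated)
Conditions: KOH (50% aq., 12 equiv), EtOH, 0 → 50 °C, 24–48 h; then 1 M HCl to pH 3
Reagents that add atoms: none
Why: Claisen–Schmidt (crossed aldol) condensation, in which hydroxide first cleaves the aryl acetate, the enolate of 4 adds to the aldehyde and the aldol loses water by E1cB to the (E)-enone, strong base being harmless here because no stereocentre exists yet.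

Step 3
Reactants: 7 (E)-1-(2,4-dihydroxyphenyl)-3-{4-hydroxy-3-[(E)-2-(4-hydroxyphenyl)ethenyl]phenyl}prop-2-en-1-one; 8 2,4-dihydroxybenzaldehyde (1.5 equiv)
Product: 9 (E)-1-(2,4-dihydroxyphenyl)-3-{3-[(2R)-1-(2,4-dihydroxyphenyl)-3-(4-hydroxyphenyl)-1-oxopropan-2-yl]-4-hydroxyphenyl}prop-2-en-1-one
Conditions: [Rh(cod)OMe]2 (5 mol%), DTBM-SEGPHOS (11 mol%, enantiomer chosen for the (R)-ketone), 1,4-dioxane, 60 °C, no added base; short silica plug, use at once
Reagents that add atoms: none
Why: Proposed new method: enantioselective phenol-directed intermolecular hydroacylation of an internal (E)-alkene (closest known chemistry: rhodium-catalysed alkene hydroacylation by chelating salicylaldehydes and the branched-selective hydroacylation of 2-vinylphenols), in which C–H oxidative addition of chelated 8 to monovalent rhodium gives an acyl–rhodium hydride that acts as acyl anion plus proton, the ring-A phenol binds the metal so that hydride goes to C-2 and rhodium to the benzylic C-3 (five-membered oxarhodacycle), the chiral bisphosphine selects the alkene face in this syn insertion, and C–C reductive elimination with retention gives the (R)-α-aryl ketone under neutral conditions that do not enolise it, with no by-product.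

Step 4
Reactants: 9 (E)-1-(2,4-dihydroxyphenyl)-3-{3-[(2R)-1-(2,4-dihydroxyphenyl)-3-(4-hydroxyphenyl)-1-oxopropan-2-yl]-4-hydroxyphenyl}prop-2-en-1-one
Product: 11 (E)-1-(2,4-dihydroxyphenyl)-3-[(2S,3S)-3-(2,4-dihydroxybenzoyl)-2-(4-hydroxyphenyl)-2,3-dihydro-1-benzofuran-5-yl]prop-2-en-1-one, via para-quinone methide 10 (not isolated)
Conditions: DDQ (1.05 equiv), 1,4-dioxane/CH2Cl2 (1:1), 0 °C → rt, dark; filter, chromatograph on neutral silica (no base)
Reagents that add atoms: none
Why: Biomimetic quinone methide cyclisation, in which DDQ dehydrogenates the 4-alkylphenol (ring B) to the para-quinone methide and the neighbouring ring-A hydroxyl adds to the methide carbon in a 5-exo oxa-1,6-addition anti to the C-3 aroyl group, so the existing C-3 centre (R in 9, named S in 11 only because the priorities change) fixes C-2 as S and the ring as trans.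

## Compound list

1 | 4-hydroxy-3-iodobenzaldehyde | O=Cc1ccc(O)c(I)c1 | starting material
2 | 4-ethenylphenyl acetate (4-acetoxystyrene) | CC(=O)Oc1ccc(C=C)cc1 | starting material
3 | 4-[(E)-2-(5-formyl-2-hydroxyphenyl)ethenyl]phenyl acetate | CC(=O)Oc1ccc(/C=C/c2cc(C=O)ccc2O)cc1 | intermediate
4 | 1-(2,4-dihydroxyphenyl)ethanone (2,4-dihydroxyacetophenone) | CC(=O)c1ccc(O)cc1O | starting material
5 | 4-hydroxy-3-[(E)-2-(4-hydroxyphenyl)ethenyl]benzaldehyde | O=Cc1ccc(O)c(/C=C/c2ccc(O)cc2)c1 | intermediate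
6 | 1-(2,4-dihydroxyphenyl)-3-hydroxy-3-{4-hydroxy-3-[(E)-2-(4-hydroxyphenyl)ethenyl]phenyl}propan-1-one (racemic carbinol) | O=C(CC(O)c1ccc(O)c(/C=C/c2ccc(O)cc2)c1)c1ccc(O)cc1O | intermediate
7 | (E)-1-(2,4-dihydroxyphenyl)-3-{4-hydroxy-3-[(E)-2-(4-hydroxyphenyl)ethenyl]phenyl}prop-2-en-1-one | O=C(/C=C/c1ccc(O)c(/C=C/c2ccc(O)cc2)c1)c1ccc(O)cc1O | intermediate
8 | 2,4-dihydroxybenzaldehyde | O=Cc1ccc(O)cc1O | starting material
9 | (E)-1-(2,4-dihydroxyphenyl)-3-{3-[(2R)-1-(2,4-dihydroxyphenyl)-3-(4-hydroxyphenyl)-1-oxopropan-2-yl]-4-hydroxyphenyl}prop-2-en-1-one | O=C(/C=C/c1ccc(O)c(c1)[C@H](C(=O)c1ccc(O)cc1O)Cc1ccc(O)cc1)c1ccc(O)cc1O | intermediate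
10 | (E)-1-(2,4-dihydroxyphenyl)-3-{3-[(2R)-1-(2,4-dihydroxyphenyl)-1-oxo-3-(4-oxocyclohexa-2,5-dien-1-ylidene)propan-2-yl]-4-hydroxyphenyl}prop-2-en-1-one | O=C(/C=C/c1ccc(O)c(c1)[C@H](C(=O)c1ccc(O)cc1O)C=C1C=CC(=O)C=C1)c1ccc(O)cc1O | intermediate
11 | (E)-1-(2,4-dihydroxyphenyl)-3-[(2S,3S)-3-(2,4-dihydroxybenzoyl)-2-(4-hydroxyphenyl)-2,3-dihydro-1-benzofuran-5-yl]prop-2-en-1-one | O=C(/C=C/c1ccc2c(c1)[C@H](C(=O)c1ccc(O)cc1O)[C@@H](c1ccc(O)cc1)O2)c1ccc(O)cc1O | target

## Step count and risks

Total steps: 4. Longest linear sequence: 4 (1 → 3 → 7 → 9 → 11).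

Steps most likely to fail:

**Step 3 (key hydroacylation).** Internal stilbenes insert slowly, five free phenols and the 2-hydroxyaryl ketone may bind rhodium, and the enantioselectivity is unproven. The fallback sets out from 7 and 8 and comes back at 11, and moves stereocontrol from the C–C to the C–O bond formation:
- 7 and 8 are joined with the achiral small-bite-angle system [Rh(cod)OMe]2/bis(dicyclohexylphosphino)methane (dioxane, 70 °C), the ligand class proven for vinylphenols, to give the racemic seco ketone F3.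
- DDQ as in step 4 gives the racemic trans-dihydrobenzofuran F4.
- K2CO3 in MeOH (rt, then AcOH) opens F4 by retro-oxa-Michael (E1cB) to the achiral open dienone F5.
- The chiral phosphoric acid TRIP (10 mol%, of the handedness that delivers (2S,3S)-11; toluene, rt) then protonates C-3 of this para-hydroxystyrene unit face-selectively, and the ring-A hydroxyl closes the resulting quinone methide/phosphate ion pair to 11. This last operation is itself a proposal; the closest known chemistry is phosphoric-acid-catalysed addition to para-quinone methides generated in situ.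

**Step 4 (DDQ ring closure).** With the 4-hydroxycinnamoyl unit present, DDQ may couple phenols, over-oxidise 11 to the benzofuran, or let 10 tautomerise. The fallback sets out from 3 and comes back at 11; the oxidation is done before the enone exists and the enone is added last without base:
- 3 is deacetylated (K2CO3, MeOH, 0 °C) and 5 is isolated.
- 5 and 8 are coupled under the step 3 conditions (the chelating salicylaldehyde is activated, the non-chelating formyl group of 5 is not) to give the aldehyde ketone F6.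
- DDQ closes it to the dihydrobenzofuran aldehyde F7.
- 2-Chloro-1-(2,4-dihydroxyphenyl)ethanone and PPh3 give the phosphonium chloride F8, and NaHCO3 converts it to the stabilised ylide F9.
- Wittig olefination of F7 with F9 (toluene, 70 °C) gives the (E)-enone 11.

**Step 2 (aldol on free phenols).** Both partners are phenoxides in KOH, so conversion may be poor. The fallback sets out from 1 and 4 and comes back at 7; the condensation is done under acid before the acid-sensitive stilbene exists:
- 1 and 4 are condensed with BF3·OEt2 (dioxane, rt) to the iodochalcone F1.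
- Heck coupling of F1 with 2 under Jeffery conditions (Pd(OAc)2, NaHCO3, Bu4NCl, DMF, 60 °C) gives the stilbene acetate F2.
- K2CO3 in MeOH (0 °C) removes the acetate to give 7.

## Further compounds

F1 | step 2 | (E)-1-(2,4-dihydroxyphenyl)-3-(4-hydroxy-3-iodophenyl)prop-2-en-1-one | O=C(/C=C/c1ccc(O)c(I)c1)c1ccc(O)cc1O
F2 | step 2 | 4-[(E)-2-{5-[(E)-3-(2,4-dihydroxyphenyl)-3-oxoprop-1-en-1-yl]-2-hydroxyphenyl}ethenyl]phenyl acetate | CC(=O)Oc1ccc(/C=C/c2cc(/C=C/C(=O)c3ccc(O)cc3O)ccc2O)cc1
F3 | step 3 | racemic (E)-1-(2,4-dihydroxyphenyl)-3-{3-[1-(2,4-dihydroxyphenyl)-3-(4-hydroxyphenyl)-1-oxopropan-2-yl]-4-hydroxyphenyl}prop-2-en-1-one | O=C(/C=C/c1ccc(O)c(c1)C(C(=O)c1ccc(O)cc1O)Cc1ccc(O)cc1)c1ccc(O)cc1O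
F4 | step 3 | racemic trans-(E)-1-(2,4-dihydroxyphenyl)-3-[3-(2,4-dihydroxybenzoyl)-2-(4-hydroxyphenyl)-2,3-dihydro-1-benzofuran-5-yl]prop-2-en-1-one | O=C(/C=C/c1ccc2c(c1)C(C(=O)c1ccc(O)cc1O)C(c1ccc(O)cc1)O2)c1ccc(O)cc1O
F5 | step 3 | 1-(2,4-dihydroxyphenyl)-2-{5-[(E)-3-(2,4-dihydroxyphenyl)-3-oxoprop-1-en-1-yl]-2-hydroxyphenyl}-3-(4-hydroxyphenyl)prop-2-en-1-one (geometry of the trisubstituted alkene not defined) | O=C(/C=C/c1ccc(O)c(c1)C(=Cc1ccc(O)cc1)C(=O)c1ccc(O)cc1O)c1ccc(O)cc1O
F6 | step 4 | 3-[(2R)-1-(2,4-dihydroxyphenyl)-3-(4-hydroxyphenyl)-1-oxopropan-2-yl]-4-hydroxybenzaldehyde | O=Cc1ccc(O)c(c1)[C@H](C(=O)c1ccc(O)cc1O)Cc1ccc(O)cc1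
F7 | step 4 | (2S,3S)-3-(2,4-dihydroxybenzoyl)-2-(4-hydroxyphenyl)-2,3-dihydro-1-benzofuran-5-carbaldehyde | O=Cc1ccc2c(c1)[C@H](C(=O)c1ccc(O)cc1O)[C@@H](c1ccc(O)cc1)O2
F8 | step 4 | [2-(2,4-dihydroxyphenyl)-2-oxoethyl](triphenyl)phosphonium chloride | O=C(C[P+](c1ccccc1)(c1ccccc1)c1ccccc1)c1ccc(O)cc1O.[Cl-]
F9 | step 4 | 1-(2,4-dihydroxyphenyl)-2-(triphenylphosphoranylidene)ethanone | O=C(C=P(c1ccccc1)(c1ccccc1)c1ccccc1)c1ccc(O)cc1O
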